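**Overview**

1. Numbering: ring B (quinone) is C1(=O), C2 (side chain), C3–H, C4(=O); ring A is C4a, C5 (OMe), C6, C7, C8 (OH), C8a.
2. Cuts: the O–Si bond of a C8 silyl ether; the C4 carbonyl back to the C4–OMe of a 1-naphthol; then ring B at C4–C3, C2–C1 and C1–C8a. This leaves an aryl(methoxy)carbene complex of zerovalent chromium (C4 on ring A), one CO ligand (C1) and a terminal alkyne carrying the whole ester chain (C3, C2). Within the alkyne, the ester O–C(=O) bond and the bond between the carbinol carbon and the alkyne (made at the ketone stage) are cut.
3. Enabling feature: ring B has oxygen at C1 and C4 and an H at C3 beside a branched carbon at C2. It is fused to a ring A whose carbons flanking C4a differ (C5 blocked by OMe, C8a free). This is exactly the pattern that a carbene carbon, H–C≡C–R and CO lay down.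
4. Forward: ring A is bought and made into the carbene complex. The alkyne is assembled from 4-methylpent-3-enoic acid, trimethylsilylacetylene and 3-methylbut-2-enoic acid. Ring B closes in the benzannulation, which also joins the two halves, and is oxidized to the quinone in the same flask. Desilylation ends the route.
5. Stereochemistry: the one S centre is set by asymmetric transfer hydrogenation of a silyl ynone (divalent ruthenium, (S,S)-TsDPEN ligand), and no later step breaks a bond at it.

Key step: step 8

Remark on the chemistry: the phenol silyl group is tert-butyldimethylsilyl throughout; in the SMILES strings carbonyl ligands on chromium are written Cr=C=O, and the η6-bound Cr(CO)3 unit of 16 is attached by a dot because a π-bond to a ring has no valence-bond notation.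

**Route**

Step 1
Reactants: 1 3-bromo-4-methoxyphenol
Product: 2 tert-butyl(3-bromo-4-methoxyphenoxy)dimethylsilane
Conditions: TBSCl, imidazole, DMF, rt
Reagents that add atoms: tert-butyldimethylsilyl chloride, CC(C)(C)[Si](C)(C)Cl
Why: Imidazole-promoted silyl ether formation on a phenol is routine, and the bulky silyl ether masks the acidic OH for the organolithium step and should tolerate the short acidic oxidation later.

Step 2
Reactants: 2 tert-butyl(3-bromo-4-methoxyphenoxy)dimethylsilane; 3 chromium hexacarbonyl
Product: 6 pentacarbonyl{[5-(tert-butyldimethylsilyloxy)-2-methoxyphenyl](methoxy)methylidene}chromium, via aryllithium 4 (not isolated), via lithium acylchromate 5 (not isolated)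
Conditions: n-BuLi, THF, −78 °C; Cr(CO)6, −78 °C to rt; then Me3OBF4, CH2Cl2, 0 °C to rt
Reagents that add atoms: trimethyloxonium tetrafluoroborate, C[O+](C)C.F[B-](F)(F)F
Why: This is the Fischer carbene synthesis, in which bromine–lithium exchange outruns ortho-metalation, the aryllithium adds to a CO ligand of zerovalent Cr(CO)6 and the hard oxonium salt methylates the acylchromate on oxygen; the silyl ether is meta to lithium, so no silyl shift to carbon is open.

Step 3
Reactants: 7 4-methylpent-3-enoic acid
Product: 8 N-methoxy-N,4-dimethylpent-3-enamide
Conditions: MeNHOMe·HCl, EDC·HCl, HOBt (cat.), N-methylmorpholine, CH2Cl2, 0 °C to rt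
Reagents that add atoms: N,O-dimethylhydroxylamine hydrochloride, CNOC.Cl
Why: Carbodiimide coupling gives the Weinreb amide under near-neutral conditions, so the β,γ double bond should not move into conjugation as it could through an acid chloride or ketene.

Step 4
Reactants: 8 N-methoxy-N,4-dimethylpent-3-enamide; 9 trimethylsilylacetylene
Product: 11 6-methyl-1-(trimethylsilyl)hept-5-en-1-yn-3-one, via lithium trimethylsilylacetylide 10 (not isolated)
Conditions: 9, n-BuLi, THF, −78 °C; add 8, −78 to −20 °C; AcOH quench at −78 °C
Reagents that add atoms: none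
Why: Acyl substitution of a Weinreb amide by a lithium acetylide stops at the ketone because the lithium chelate of the tetrahedral adduct holds until the cold acetic acid quench, which also releases the ynone without free base that could shift its double bond.

Step 5
Reactants: 11 6-methyl-1-(trimethylsilyl)hept-5-en-1-yn-3-one
Product: 12 (3S)-6-methyl-1-(trimethylsilyl)hept-5-en-1-yn-3-ol
Conditions: Ru[(S,S)-TsNCH(Ph)CH(Ph)NH](η6-p-cymene) (1–2 mol %), i-PrOH, rt
Reagents that add atoms: none
Why: In this Noyori asymmetric transfer hydrogenation of an ynone the amido complex of divalent ruthenium takes hydrogen from isopropanol and passes hydride and proton to the ketone through a six-membered transition state with the alkynyl group in the place usually held by aryl, so the (S,S) ligand is expected to give the S carbinol, and the absence of added base protects the acidic allylic CH2.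

Step 6
Reactants: 12 (3S)-6-methyl-1-(trimethylsilyl)hept-5-en-1-yn-3-ol
Product: 13 (3S)-6-methylhept-5-en-1-yn-3-ol
Conditions: K2CO3 (cat.), MeOH, 0 °C to rt; careful concentration (volatile product)
Reagents that add atoms: none
Why: Carbonate-catalysed methanolysis cleaves only the C(sp)–Si bond (protodesilylation of a silyl alkyne) and is placed before esterification because the same medium would transesterify the senecioate.

Step 7
Reactants: 13 (3S)-6-methylhept-5-en-1-yn-3-ol; 14 3-methylbut-2-enoic acid
Product: 15 (3S)-6-methylhept-5-en-1-yn-3-yl 3-methylbut-2-enoate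
Conditions: DCC, DMAP (cat.), CH2Cl2, 0 °C to rt
Reagents that add atoms: none
Why: Steglich esterification acylates the secondary propargylic alcohol through the acylpyridinium with retention (no bond at the stereocentre is broken) and avoids the acid chloride and amine pairing that leads through a vinylketene to the deconjugated 3-methylbut-3-enoate.

Step 8
Reactants: 6 pentacarbonyl{[5-(tert-butyldimethylsilyloxy)-2-methoxyphenyl](methoxy)methylidene}chromium; 15 (3S)-6-methylhept-5-en-1-yn-3-yl 3-methylbut-2-enoate
Product: 18 (1S)-1-[8-(tert-butyldimethylsilyloxy)-5-methoxy-1,4-dioxo-1,4-dihydronaphthalen-2-yl]-4-methylpent-3-en-1-yl 3-methylbut-2-enoate, via tricarbonylchromium naphthol complex 16 (not isolated), via free naphthol 17 (not isolated)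
Conditions: 15 (1.3 equiv), degassed THF (0.05 M), 50 °C, Ar; then (NH4)2Ce(NO3)6 (6 equiv), MeCN/H2O, 0 °C
Reagents that add atoms: water, O
Why: Thermal loss of one CO from 6 lets the terminal alkyne of 15 bind and insert into the Cr=C bond so that the carbene carbon (future C4) bonds to the unsubstituted alkyne carbon (C3); CO then inserts at the new carbene carbon (C2) to give a chromium-bound dienylketene, whose ketene carbon (C1) bonds to the only free ortho carbon of the aryl group (C8a), and tautomerization leaves the naphthol as its Cr(CO)3 complex 16. This is the Dötz benzannulation of an aryl(alkoxy)carbene complex of zerovalent chromium with a terminal alkyne, followed by its customary oxidative work-up, in which tetravalent cerium first strips the metal to free naphthol 17 and then oxidizes the para-methoxynaphthol ring to the quinone, water attacking C4 and methanol leaving. Ring B is the only ring closed, by 6π electrocyclization of the dienylketene (C1–C8a) after the intermolecular bonds C4–C3 and C2–C1 have formed. No stereocentre is created; the S carbinol carbon of 15 is carried through with none of its bonds broken, and the planar chirality of 16 is lost on decomplexation. Regioselective insertion rests on the size difference between H and the branched carbinol carbon at the two alkyne ends, which places the side chain next to the CO-derived C1, and the direction of ring closure is fixed because the other ortho position carries the methoxy group. Chemoselectivity should follow because the trisubstituted alkenes are poor ligands and sit too close to the alkyne for intramolecular cyclopropanation, because the free naphthol ring is oxidized far faster than the methoxy/silyloxy ring (which the new quinone deactivates further), and because oxidation in the same flask at 0 °C gives the ortho-hydroxybenzylic ester of 17 no time to ionize.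

Step 9
Reactants: 18 (1S)-1-[8-(tert-butyldimethylsilyloxy)-5-methoxy-1,4-dioxo-1,4-dihydronaphthalen-2-yl]-4-methylpent-3-en-1-yl 3-methylbut-2-enoate
Product: 19 (1S)-1-(8-hydroxy-5-methoxy-1,4-dioxo-1,4-dihydronaphthalen-2-yl)-4-methylpent-3-en-1-yl 3-methylbut-2-enoate (CNP0299347.1)
Conditions: HF·pyridine, pyridine, THF, 0 °C
Reagents that add atoms: none
Why: Fluoride cleavage of an aryl silyl ether is made especially easy here by the peri carbonyl, which turns the phenoxide into a good leaving group, and the buffered non-basic medium should leave the quinone, the ester and the stereocentre untouched.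

**Compound list**

1 | 3-bromo-4-methoxyphenol | COc1ccc(O)cc1Br | starting material
2 | tert-butyl(3-bromo-4-methoxyphenoxy)dimethylsilane | COc1ccc(O[Si](C)(C)C(C)(C)C)cc1Br | intermediate
3 | chromium hexacarbonyl, Cr(CO)6 | O=C=[Cr](=C=O)(=C=O)(=C=O)(=C=O)=C=O | starting material
4 | [5-(tert-butyldimethylsilyloxy)-2-methoxyphenyl]lithium (not isolated) | [Li]c1cc(O[Si](C)(C)C(C)(C)C)ccc1OC | intermediate
5 | lithium pentacarbonyl{[5-(tert-butyldimethylsilyloxy)-2-methoxyphenyl](oxido)methylidene}chromate (not isolated) | [Li+].[O-]C(=[Cr](=C=O)(=C=O)(=C=O)(=C=O)=C=O)c1cc(O[Si](C)(C)C(C)(C)C)ccc1OC | intermediate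
6 | pentacarbonyl{[5-(tert-butyldimethylsilyloxy)-2-methoxyphenyl](methoxy)methylidene}chromium | COC(=[Cr](=C=O)(=C=O)(=C=O)(=C=O)=C=O)c1cc(O[Si](C)(C)C(C)(C)C)ccc1OC | intermediate
7 | 4-methylpent-3-enoic acid | CC(C)=CCC(=O)O | starting material
8 | N-methoxy-N,4-dimethylpent-3-enamide | CC(C)=CCC(=O)N(C)OC | intermediate
9 | trimethylsilylacetylene | C#C[Si](C)(C)C | starting material
10 | lithium (trimethylsilyl)acetylide (not isolated) | [Li]C#C[Si](C)(C)C | intermediate
11 | 6-methyl-1-(trimethylsilyl)hept-5-en-1-yn-3-one | CC(C)=CCC(=O)C#C[Si](C)(C)C | intermediate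
12 | (3S)-6-methyl-1-(trimethylsilyl)hept-5-en-1-yn-3-ol | C[Si](C)(C)C#C[C@H](CC=C(C)C)O | intermediate
13 | (3S)-6-methylhept-5-en-1-yn-3-ol | C#C[C@H](CC=C(C)C)O | intermediate
14 | 3-methylbut-2-enoic acid | CC(C)=CC(=O)O | starting material
15 | (3S)-6-methylhept-5-en-1-yn-3-yl 3-methylbut-2-enoate | C#C[C@H](CC=C(C)C)OC(=O)C=C(C)C | intermediate
16 | tricarbonylchromium η6 complex of naphthol 17, metal on the newly formed ring (not isolated) | COc1ccc(O[Si](C)(C)C(C)(C)C)c2c(O)c([C@H](CC=C(C)C)OC(=O)C=C(C)C)cc(OC)c12.O=C=[Cr](=C=O)=C=O | intermediate
17 | (1S)-1-[8-(tert-butyldimethylsilyloxy)-1-hydroxy-4,5-dimethoxynaphthalen-2-yl]-4-methylpent-3-en-1-yl 3-methylbut-2-enoate (not isolated) | COc1ccc(O[Si](C)(C)C(C)(C)C)c2c(O)c([C@H](CC=C(C)C)OC(=O)C=C(C)C)cc(OC)c12 | intermediate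
18 | (1S)-1-[8-(tert-butyldimethylsilyloxy)-5-methoxy-1,4-dioxo-1,4-dihydronaphthalen-2-yl]-4-methylpent-3-en-1-yl 3-methylbut-2-enoate | COc1ccc(O[Si](C)(C)C(C)(C)C)c2c1C(=O)C=C([C@H](CC=C(C)C)OC(=O)C=C(C)C)C2=O | intermediate
19 | (1S)-1-(8-hydroxy-5-methoxy-1,4-dioxo-1,4-dihydronaphthalen-2-yl)-4-methylpent-3-en-1-yl 3-methylbut-2-enoate (CNP0299347.1) | COc1ccc(O)c2c1C(=O)C=C([C@H](CC=C(C)C)OC(=O)C=C(C)C)C2=O | target

**Count and risks**

Total step count: 9. Longest linear sequence: 7 steps (steps 3 to 9, from acid 7); the arene branch (steps 1 and 2) joins at step 8.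

Steps most likely to fail:

1. Step 8. The senecioate may be lost by ionization at the carbinol carbon, either at the chromium vinylcarbene stage or from the electron-rich ortho-hydroxybenzylic naphthol through an ortho-quinone methide. Ring closure may also occur without CO insertion, or the silyl group may migrate across the peri positions so that the wrong ring is oxidized. The fallback puts the ester on last; it sets out from 13 (with 6) and comes back to the route at 19. Alkynol 13 is silylated (TBSCl, imidazole) to tert-butyl(dimethyl){[(3S)-6-methylhept-5-en-1-yn-3-yl]oxy}silane F1, whose silyloxy group is a poor leaving group. Benzannulation of F1 with 6 under the conditions of step 8 should pass through the tricarbonylchromium naphthol complex F2 and the free bis-silyl naphthol F3, and the (NH4)2Ce(NO3)6 work-up should give the bis-silyl quinone F4. HF·pyridine then removes both silyl groups to give the hydroxy quinone F5. Steglich esterification of F5 with 14 (DCC, DMAP) should acylate the secondary alcohol in preference to the hydrogen-bonded peri phenol and give 19.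

2. Step 5. The β,γ double bond may migrate into conjugation with the ynone under the basic amido catalyst before hydride transfer, or facial discrimination between a slender alkynyl group and a primary allylic CH2 may be weak. The fallback sets the stereocentre by allylboration and bypasses the ynone; it sets out from 9 and comes back at 12. Acetylide 10, made from 9 as in step 4, is formylated with DMF to 3-(trimethylsilyl)prop-2-ynal F6. Allylboration with (−)-Ipc2B(allyl) (from (−)-Ipc2BOMe and allylmagnesium bromide, Et2O, −78 °C, ethanolamine work-up) is expected to attack the Si face, as it does with benzaldehyde, and give (3S)-1-(trimethylsilyl)hex-5-en-1-yn-3-ol F7. Cross-metathesis of F7 with excess 2-methylbut-2-ene (second-generation Grubbs catalyst RuCl2(=CHPh)(H2IMes)(PCy3), CH2Cl2, 40 °C) exchanges the terminal CH2 for the isopropylidene group and gives 12.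

3. Step 4. The acetylide may act as a base on the doubly activated CH2 of 8 instead of adding, and the double bond may migrate when the adduct collapses. The fallback replaces acyl substitution by carbonyl addition and oxidation; it sets out from 8 and comes back at 11. Amide 8 is reduced with i-Bu2AlH at −78 °C to 4-methylpent-3-enal F8, which is used at once. Acetylide 10 adds to it at −78 °C to give racemic 6-methyl-1-(trimethylsilyl)hept-5-en-1-yn-3-ol F9. Oxidation of F9 with Dess–Martin periodinane buffered with NaHCO3 (or with MnO2) gives 11 without exposure to base.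

**Further compounds**

F1 | step 8 | tert-butyl(dimethyl){[(3S)-6-methylhept-5-en-1-yn-3-yl]oxy}silane | C#C[C@H](CC=C(C)C)O[Si](C)(C)C(C)(C)C
F2 | step 8 | tricarbonylchromium η6 complex of naphthol F3 | COc1ccc(O[Si](C)(C)C(C)(C)C)c2c(O)c([C@H](CC=C(C)C)O[Si](C)(C)C(C)(C)C)cc(OC)c12.O=C=[Cr](=C=O)=C=O
F3 | step 8 | 8-(tert-butyldimethylsilyloxy)-2-[(1S)-1-(tert-butyldimethylsilyloxy)-4-methylpent-3-en-1-yl]-4,5-dimethoxynaphthalen-1-ol | COc1ccc(O[Si](C)(C)C(C)(C)C)c2c(O)c([C@H](CC=C(C)C)O[Si](C)(C)C(C)(C)C)cc(OC)c12
F4 | step 8 | 8-(tert-butyldimethylsilyloxy)-2-[(1S)-1-(tert-butyldimethylsilyloxy)-4-methylpent-3-en-1-yl]-5-methoxynaphthalene-1,4-dione | COc1ccc(O[Si](C)(C)C(C)(C)C)c2c1C(=O)C=C([C@H](CC=C(C)C)O[Si](C)(C)C(C)(C)C)C2=O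
F5 | step 8 | 8-hydroxy-2-[(1S)-1-hydroxy-4-methylpent-3-en-1-yl]-5-methoxynaphthalene-1,4-dione | COc1ccc(O)c2c1C(=O)C=C([C@H](CC=C(C)C)O)C2=O
F6 | step 5 | 3-(trimethylsilyl)prop-2-ynal | C[Si](C)(C)C#CC=O
F7 | step 5 | (3S)-1-(trimethylsilyl)hex-5-en-1-yn-3-ol | C[Si](C)(C)C#C[C@H](CC=C)O
F8 | step 4 | 4-methylpent-3-enal | CC(C)=CCC=O
F9 | step 4 | rac-6-methyl-1-(trimethylsilyl)hept-5-en-1-yn-3-ol | CC(C)=CCC(O)C#C[Si](C)(C)C
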